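Ring B (C5, C6, C8, C9, C10) is treated as a contracted cyclohexene whose extruded carbon survives as the C7 carboxyl on C6. Everything rests on one intramolecular Diels–Alder reaction that joins C8 to C9 and C5 to C10: a (Z)-enoate (C9=C10, C20 ester on C10) adds to the 2-oxydiene C5=C6–C7(O)=C8 of a 2-alkenyl-4,5-dihydrofuran whose ring oxygen sits on C13 and whose C13 side chain (C12, C11) is the tether. One operation closes ring C and a six-membered ring B and sets C5, C8, C9 and C10 from C13 alone; the bridging enol ether then releases the C7 ketone (Wolff contraction) and the C13 alcohol (radical closure of ring D).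

Key step: step 11

Remark: atoms carry gibberellane numbers (C1–C20); β is the face that bears H5, H9 and C15, α the face that bears C20, C19 and C14; (S)-1,2-epoxy-5-hexene is taken as commercially available.

Step 1
Reactants: 1 5-(trimethylsilyl)pent-4-ynoic acid; 2 (2S)-2-(but-3-en-1-yl)oxirane
Product: 4 (5S)-5-(but-3-en-1-yl)-3-[3-(trimethylsilyl)prop-2-yn-1-yl]oxolan-2-one (C3 epimers), via hydroxy acid 3 (not isolated)
Conditions: LiN(iPr)2 (2.2 equiv), THF, −78 → 0 °C; 2, 0 → 40 °C; aq. HCl; TsOH (cat.), PhMe, 80 °C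
Reagents that add atoms: none
Why: The carboxylic acid dianion opens the terminal epoxide at its CH2 terminus (SN2 epoxide alkylation) and the γ-hydroxy acid lactonises, so the C13–O centre of 2 is carried over untouched, while the new α-centre (future C8) needs no control because it becomes sp2.

Step 2
Reactants: 4 lactone from step 1
Product: 6 (5S)-5-(3-hydroxypropyl)-3-[3-(trimethylsilyl)prop-2-yn-1-yl]oxolan-2-one, via aldehyde 5 (not isolated)
Conditions: O3, CH2Cl2/MeOH, −78 °C (indicator end point); NaBH4, −78 → 0 °C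
Reagents that add atoms: ozone, [O-][O+]=O
Why: Ozonolysis with reductive work-up should cleave the monosubstituted alkene much faster than the silyl alkyne, and borohydride takes the ozonide through the aldehyde to the primary alcohol (future C9–O); no stereocentre is touched.

Step 3
Reactants: 6 hydroxy lactone
Product: 7 (5S)-5-{3-[tert-butyl(dimethyl)silyl]oxypropyl}-3-[3-(trimethylsilyl)prop-2-yn-1-yl]oxolan-2-one
Conditions: t-BuMe2SiCl, imidazole, DMF, 0 °C
Reagents that add atoms: tert-butyl(chloro)dimethylsilane, CC(C)(C)[Si](C)(C)Cl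
Why: Routine silylation of the primary alcohol masks it for the enolisation of step 4.

Step 4
Reactants: 7 silyl ether lactone
Product: 8 (5S)-5-{3-[tert-butyl(dimethyl)silyl]oxypropyl}-3-[3-(trimethylsilyl)prop-2-yn-1-yl]-4,5-dihydrofuran-2-yl diphenyl phosphate
Conditions: KN(SiMe3)2, THF/HMPA, −78 °C; ClP(O)(OPh)2
Reagents that add atoms: diphenyl chlorophosphate, O=P(Cl)(Oc1ccccc1)Oc1ccccc1
Why: O-Phosphorylation of the potassium lactone enolate should give the cyclic ketene acetal phosphate, a vinyl electrophile for cross-coupling; both α-epimers converge on the same enol phosphate.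

Step 5
Reactants: 9 tert-butyl but-3-enoate; 10 2-ethenyl-4,4,5,5-tetramethyl-1,3,2-dioxaborolane
Product: 11 tert-butyl (3E)-4-(4,4,5,5-tetramethyl-1,3,2-dioxaborolan-2-yl)but-3-enoate
Conditions: second-generation Grubbs catalyst RuCl2(=CHPh)(PCy3)(H2IMes) (3 mol %), CH2Cl2, 40 °C
Reagents that add atoms: none
Why: Olefin cross-metathesis of a terminal alkene with the vinylboronate should give the (E)-alkenylboronate under thermodynamic control.

Step 6
Reactants: 8 enol phosphate; 11 alkenylboronate
Product: 12 tert-butyl (3E)-4-[(5S)-5-{3-[tert-butyl(dimethyl)silyl]oxypropyl}-3-[3-(trimethylsilyl)prop-2-yn-1-yl]-4,5-dihydrofuran-2-yl]but-3-enoate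
Conditions: Pd(PPh3)4 (5 mol %), K3PO4 (aq.), THF, 40 °C; work-up on Et3N-deactivated silica
Reagents that add atoms: none
Why: Suzuki–Miyaura coupling at zerovalent palladium should join C7 to C6 with retention of the (E)-C5=C6 geometry, and the dihydrofuran ring itself fixes the enol ether geometry (ring oxygen cis to C14, propargyl carbon C15 cis to C6).

Step 7
Reactants: 12 bis-silylated dienol ether
Product: 13 tert-butyl (3E)-4-[(5S)-5-(3-hydroxypropyl)-3-(prop-2-yn-1-yl)-4,5-dihydrofuran-2-yl]but-3-enoate
Conditions: Bu4NF, THF, 0 °C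
Reagents that add atoms: none
Why: Fluoride desilylation should remove the primary silyl ether and the C(sp)–Si group in one operation and leave the base-stable dienol ether intact.

Step 8
Reactants: 13 hydroxy dienol ether
Product: 14 tert-butyl (3E)-4-[(5S)-5-(3-oxopropyl)-3-(prop-2-yn-1-yl)-4,5-dihydrofuran-2-yl]but-3-enoate
Conditions: SO3·pyridine, Me2SO, iPr2NEt, CH2Cl2, 0 °C
Reagents that add atoms: none
Why: Parikh–Doering oxidation runs under basic, non-acidic conditions, so the C9 aldehyde should form without hydrolysis of the dienol ether.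

Step 9
Reactants: 15 methyl 2-[bis(2,2,2-trifluoroethoxy)phosphoryl]acetate (excess); 16 methyl prop-2-enoate
Product: 17 dimethyl 2-[bis(2,2,2-trifluoroethoxy)phosphoryl]pentanedioate
Conditions: DBU (0.1 equiv), THF, 0 °C
Reagents that add atoms: none
Why: Base-catalysed Michael addition of the phosphonoacetate carbanion to the acrylate should attach the C1–C2–C3 ester chain to the future C10; the excess of 15 suppresses double addition.

Step 10
Reactants: 14 aldehyde; 17 phosphonate
Product: 18 dimethyl (2Z)-2-{3-[(2S)-5-[(1E)-4-tert-butoxy-4-oxobut-1-en-1-yl]-4-(prop-2-yn-1-yl)-2,3-dihydrofuran-2-yl]propylidene}pentanedioate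
Conditions: KN(SiMe3)2, 18-crown-6, THF, −78 °C
Reagents that add atoms: none
Why: Still–Gennari olefination with the bis(trifluoroethyl) phosphonate under dissociating conditions should give the (Z)-trisubstituted enoate by kinetic control, placing C11 cis to the C20 ester.

Step 11
Reactants: 18 tetraenyne triester (dienol ether plus (Z)-enoate)
Product: 20 13-hydroxy-7-oxo keto triester with rings B (six-membered) and C closed cis-fused, 5α-CH2CO2tBu, 5β-H, 8β-propargyl, 9β-H, 10α-CO2Me, 10β-CH2CH2CO2Me (in equilibrium with its bridged hemiketal), via cycloadduct 19 (not isolated)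
Conditions: PhMe (0.005 M), BHT (cat.), N,O-bis(trimethylsilyl)acetamide (0.2 equiv), 130 °C, sealed tube; then oxalic acid, THF/H2O, 0 → 20 °C
Reagents that add atoms: water, O
Why: A thermal, concerted but asynchronous normal-demand intramolecular Diels–Alder reaction (closest known type: cycloaddition of a 1,7,9-decatriene whose diene is a cyclic 2-alkoxydiene) joins the largest HOMO coefficient of the dienol ether (C8) to the β-carbon of the enoate (C9), so tether and electronics ask for the same regiochemistry (oxygen on C7 para to the ester-bearing C10). Ring B (six-membered at this stage: C5, C6, C7, C8, C9, C10) is closed by the cycloaddition itself and ring C (C8, C9, C11, C12, C13, C14) by the four-atom tether, a fused closure held inside a 6-oxabicyclo[3.2.1]octane. C8 is set by C13, because the C12–C11 chain reaches only the face of the dihydrofuran on which it stands; C9 follows because the dihydrofuran forces the tether endo, which puts C11 cis to C14 and H9 cis to C15 (the exo alternative cannot span the ring). C10 is set by the (Z)-enoate, which carries the C20 ester endo together with C11 (C20 α, C1 β), and C5 by the (E)-C5=C6 bond, which holds C4 outside and hence cis to C14 (H5 β). The step needs the cycloaddition to outrun the [1,5]-hydrogen shift from C15 and any acid-induced hydrolysis or geometric isomerisation, which the activated dienophile, the electron-rich diene, high dilution, the radical inhibitor and the acid scavenger should secure. Aqueous acid then hydrolyses the bridging enol ether of 19 to the C7 ketone and the C13 alcohol.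

Step 12
Reactants: 20 hydroxy ketone
Product: 21 13-O-(1H-imidazol-1-ylcarbonothioyl) derivative of 20
Conditions: 1,1'-thiocarbonyldiimidazole, DMAP, ClCH2CH2Cl, 60 °C
Reagents that add atoms: 1,1'-thiocarbonyldiimidazole, S=C(n1ccnc1)n1ccnc1
Why: The secondary C13 alcohol of the open hydroxy ketone, which equilibrates with the hemiketal, should be acylated to the thiocarbonyl derivative needed for Barton–McCombie-type radical generation.

Step 13
Reactants: 21 thiocarbonylimidazolide
Product: 22 7-oxo tricycle with rings B (six-membered), C and D closed (16-methylene bicyclo[3.2.1]octane), 10α-CO2Me, 10β-CH2CH2CO2Me, 5α-CH2CO2tBu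
Conditions: Bu3SnH (slow addition), AIBN, PhH, 80 °C
Reagents that add atoms: none
Why: Tin-mediated C–O homolysis gives the C13 radical, which should add 5-exo-dig to the alkyne held on C8 (radical cyclisation) once ring C has flipped to place C15 axial; only the bridging mode cis to C15 is geometrically possible, so C13 is set by the ring, and the vinyl radical is reduced to the exocyclic methylene.

Step 14
Reactants: 22 tricyclic ketone
Product: 24 6-diazo-7-ketone, via trifluoroacetyl ketone 23 (not isolated)
Conditions: LiN(SiMe3)2, THF, −78 °C; CF3CO2CH2CF3; aq. HCl work-up; then MeSO2N3, Et3N, MeCN, 20 °C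
Reagents that add atoms: methanesulfonyl azide, CS(=O)(=O)N=[N+]=[N-]; 2,2,2-trifluoroethyl trifluoroacetate (atoms only in 23), O=C(OCC(F)(F)F)C(F)(F)F
Why: C6 is the only enolisable position of the C7 ketone and the ketone is far more acidic than the esters, so trifluoroacetylation followed by deacylative Regitz diazo transfer should give the α-diazo ketone.

Step 15
Reactants: 24 diazo ketone
Product: 26 ring-B-contracted 7-tert-butyl ester (C6 epimers), via ketene 25 (not isolated)
Conditions: hν (365 nm), t-BuOH/THF, 20 °C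
Reagents that add atoms: tert-butanol, CC(C)(C)O
Why: Photochemical Wolff rearrangement should shift C8 from C7 to C6 with retention at C8 and tert-butanol traps the ketene, which contracts ring B and leaves C7 as the ester on C6; C6 forms as an epimeric mixture that is equilibrated in step 16.

Step 16
Reactants: 26 contracted triester
Product: 28 3-oxo-4β-methyl-4α-(tert-butoxycarbonyl) tetracycle (ring A closed, 6β-CO2tBu, 10α-CO2Me), via keto ester 27 (not isolated)
Conditions: KOtBu, t-BuOH/THF, 0 → 25 °C; AcOH to neutrality; then K2CO3, MeI, DMF, 25 °C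
Reagents that add atoms: iodomethane, CI
Why: In this Dieckmann condensation the C4 enolate should close onto the unhindered C3 methyl ester and be drained as the stabilised β-keto ester enolate (closure from C6 would give a bridged, non-enolisable keto ester that reverts by retro-Claisen, and the tert-butyl esters are poor electrophiles), while KOtBu equilibrates C6 to the less hindered β-ester trans to C4; C-methylation then occurs on the β face, anti to the axial C20 ester on C10, giving 4β-methyl and 4α-ester.

Step 17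
Reactants: 28 β-keto ester
Product: 29 3β-hydroxy-4β-methyl tetracyclic triester (7- and 19-tert-butyl esters, 20-methyl ester)
Conditions: K[HB(sBu)3], THF, −78 °C
Reagents that add atoms: none
Why: The bulky borohydride attacks the C3 ketone along the equatorial trajectory, since the 1,3-diaxial hydrogens at C1 and C5 block axial attack, so the axial 3β-alcohol should result by diastereoselective ketone reduction; the esters are inert at −78 °C.

Step 18
Reactants: 29 hydroxy triester
Product: 30 3β-hydroxy-20-methoxy-20-oxogibberell-16-ene-7,19-dioic acid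
Conditions: Me3SiOTf, 2,6-lutidine, CH2Cl2, 0 → 20 °C; then H2O/MeOH
Reagents that add atoms: none
Why: Silyl triflate-mediated cleavage of the tert-butyl esters (loss of isobutene through the silyl esters) should free both acids under buffered conditions that spare the acid-sensitive exocyclic alkene and the methyl ester.

Step 19
Reactants: 30 hydroxy diacid methyl ester
Product: 31 3β-hydroxy-20-oxogibberell-16-ene-7,19-dioic acid (the target gibberellin)
Conditions: iBu2AlH (6 equiv), CH2Cl2/THF, −78 → −40 °C; MeOH, then aq. KNaC4H4O6 and citric acid (pH 4)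
Reagents that add atoms: none
Why: Once the acidic hydrogens are consumed as aluminium carboxylates and alkoxide, which resist hydride at low temperature, the C20 methyl ester is the only reducible group, and its tetrahedral aluminate, stabilised at low temperature and by the neighbouring C19 carboxylate, should collapse to the aldehyde only on work-up (partial ester reduction with iBu2AlH).

Compound list
1 | 5-(trimethylsilyl)pent-4-ynoic acid | C[Si](C)(C)C#CCCC(=O)O | starting material
2 | (2S)-2-(but-3-en-1-yl)oxirane | C=CCC[C@H]1CO1 | starting material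
3 | (4S)-4-hydroxy-2-[3-(trimethylsilyl)prop-2-yn-1-yl]oct-7-enoic acid (C2 epimers) | C=CCC[C@H](O)CC(CC#C[Si](C)(C)C)C(=O)O | intermediate
4 | (5S)-5-(but-3-en-1-yl)-3-[3-(trimethylsilyl)prop-2-yn-1-yl]oxolan-2-one (C3 epimers) | C=CCC[C@H]1CC(CC#C[Si](C)(C)C)C(=O)O1 | intermediate
5 | 3-{(2S)-5-oxo-4-[3-(trimethylsilyl)prop-2-yn-1-yl]oxolan-2-yl}propanal | O=CCC[C@H]1CC(CC#C[Si](C)(C)C)C(=O)O1 | intermediate
6 | (5S)-5-(3-hydroxypropyl)-3-[3-(trimethylsilyl)prop-2-yn-1-yl]oxolan-2-one | OCCC[C@H]1CC(CC#C[Si](C)(C)C)C(=O)O1 | intermediate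
7 | (5S)-5-{3-[tert-butyl(dimethyl)silyl]oxypropyl}-3-[3-(trimethylsilyl)prop-2-yn-1-yl]oxolan-2-one | CC(C)(C)[Si](C)(C)OCCC[C@H]1CC(CC#C[Si](C)(C)C)C(=O)O1 | intermediate
8 | (5S)-5-{3-[tert-butyl(dimethyl)silyl]oxypropyl}-3-[3-(trimethylsilyl)prop-2-yn-1-yl]-4,5-dihydrofuran-2-yl diphenyl phosphate | CC(C)(C)[Si](C)(C)OCCC[C@H]1CC(CC#C[Si](C)(C)C)=C(OP(=O)(Oc2ccccc2)Oc2ccccc2)O1 | intermediate
9 | tert-butyl but-3-enoate | C=CCC(=O)OC(C)(C)C | starting material
10 | 2-ethenyl-4,4,5,5-tetramethyl-1,3,2-dioxaborolane | C=CB1OC(C)(C)C(C)(C)O1 | starting material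
11 | tert-butyl (3E)-4-(4,4,5,5-tetramethyl-1,3,2-dioxaborolan-2-yl)but-3-enoate | CC(C)(C)OC(=O)C/C=C/B1OC(C)(C)C(C)(C)O1 | intermediate
12 | tert-butyl (3E)-4-[(5S)-5-{3-[tert-butyl(dimethyl)silyl]oxypropyl}-3-[3-(trimethylsilyl)prop-2-yn-1-yl]-4,5-dihydrofuran-2-yl]but-3-enoate | CC(C)(C)[Si](C)(C)OCCC[C@H]1CC(CC#C[Si](C)(C)C)=C(/C=C/CC(=O)OC(C)(C)C)O1 | intermediate
13 | tert-butyl (3E)-4-[(5S)-5-(3-hydroxypropyl)-3-(prop-2-yn-1-yl)-4,5-dihydrofuran-2-yl]but-3-enoate | OCCC[C@H]1CC(CC#C)=C(/C=C/CC(=O)OC(C)(C)C)O1 | intermediate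
14 | tert-butyl (3E)-4-[(5S)-5-(3-oxopropyl)-3-(prop-2-yn-1-yl)-4,5-dihydrofuran-2-yl]but-3-enoate | O=CCC[C@H]1CC(CC#C)=C(/C=C/CC(=O)OC(C)(C)C)O1 | intermediate
15 | methyl 2-[bis(2,2,2-trifluoroethoxy)phosphoryl]acetate | COC(=O)CP(=O)(OCC(F)(F)F)OCC(F)(F)F | starting material
16 | methyl prop-2-enoate | C=CC(=O)OC | starting material
17 | dimethyl 2-[bis(2,2,2-trifluoroethoxy)phosphoryl]pentanedioate | COC(=O)CCC(C(=O)OC)P(=O)(OCC(F)(F)F)OCC(F)(F)F | intermediate
18 | dimethyl (2Z)-2-{3-[(2S)-5-[(1E)-4-tert-butoxy-4-oxobut-1-en-1-yl]-4-(prop-2-yn-1-yl)-2,3-dihydrofuran-2-yl]propylidene}pentanedioate | C#CCC1=C(/C=C/CC(=O)OC(C)(C)C)O[C@@H](CC/C=C(\C(=O)OC)CCC(=O)OC)C1 | intermediate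
19 | cycloadduct: bridged enol ether (C6=C7–O–C13), rings B (six-membered) and C closed, 5α-CH2CO2tBu, 8β-propargyl, 10α-CO2Me, 10β-CH2CH2CO2Me | C#CC[C@]12C[C@@H]3CC[C@H]1[C@](C(=O)OC)(CCC(=O)OC)[C@@H](CC(=O)OC(C)(C)C)C=C2O3 | intermediate
20 | 13-hydroxy-7-oxo keto triester (open form of the hemiketal), substituents as in 19 | C#CC[C@]12C[C@@H](O)CC[C@H]1[C@](C(=O)OC)(CCC(=O)OC)[C@@H](CC(=O)OC(C)(C)C)CC2=O | intermediate
21 | 13-O-(1H-imidazol-1-ylcarbonothioyl) derivative of 20 | C#CC[C@]12C[C@@H](OC(=S)n3ccnc3)CC[C@H]1[C@](C(=O)OC)(CCC(=O)OC)[C@@H](CC(=O)OC(C)(C)C)CC2=O | intermediate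
22 | 7-oxo tricycle, rings B (six-membered), C and D closed, 16-methylene | C=C1C[C@]23C[C@H]1CC[C@H]2[C@](C(=O)OC)(CCC(=O)OC)[C@@H](CC(=O)OC(C)(C)C)CC3=O | intermediate
23 | 6-(trifluoroacetyl) derivative of 22 | C=C1C[C@]23C[C@H]1CC[C@H]2[C@](C(=O)OC)(CCC(=O)OC)[C@@H](CC(=O)OC(C)(C)C)C(C(=O)C(F)(F)F)C3=O | intermediate
24 | 6-diazo-7-ketone | C=C1C[C@]23C[C@H]1CC[C@H]2[C@](C(=O)OC)(CCC(=O)OC)[C@@H](CC(=O)OC(C)(C)C)C(=[N+]=[N-])C3=O | intermediate
25 | ring-contracted ketene (C6=C7=O) | C=C1C[C@]23C[C@H]1CC[C@H]2[C@](C(=O)OC)(CCC(=O)OC)[C@@H](CC(=O)OC(C)(C)C)C3=C=O | intermediate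
26 | ring-B-contracted 7-tert-butyl ester (C6 epimers), 10α-CO2Me, 10β-CH2CH2CO2Me, 5α-CH2CO2tBu | C=C1C[C@]23C[C@H]1CC[C@H]2[C@](C(=O)OC)(CCC(=O)OC)[C@@H](CC(=O)OC(C)(C)C)C3C(=O)OC(C)(C)C | intermediate
27 | 3-oxo-4-(tert-butoxycarbonyl) tetracycle (ring A closed, C4–H, 6β-CO2tBu) | C=C1C[C@]23C[C@H]1CC[C@H]2[C@]1(C(=O)OC)CCC(=O)C(C(=O)OC(C)(C)C)[C@H]1[C@@H]3C(=O)OC(C)(C)C | intermediate
28 | 3-oxo-4β-methyl-4α-(tert-butoxycarbonyl) tetracycle | C=C1C[C@]23C[C@H]1CC[C@H]2[C@]1(C(=O)OC)CCC(=O)[C@@](C)(C(=O)OC(C)(C)C)[C@H]1[C@@H]3C(=O)OC(C)(C)C | intermediate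
29 | 3β-hydroxy triester (7- and 19-tert-butyl esters, 20-methyl ester) | C=C1C[C@]23C[C@H]1CC[C@H]2[C@]1(C(=O)OC)CC[C@H](O)[C@@](C)(C(=O)OC(C)(C)C)[C@H]1[C@@H]3C(=O)OC(C)(C)C | intermediate
30 | 3β-hydroxy-20-methoxy-20-oxogibberell-16-ene-7,19-dioic acid | C=C1C[C@]23C[C@H]1CC[C@H]2[C@]1(C(=O)OC)CC[C@H](O)[C@@](C)(C(=O)O)[C@H]1[C@@H]3C(=O)O | intermediate
31 | 3β-hydroxy-20-oxogibberell-16-ene-7,19-dioic acid (the target gibberellin) | C=C1C[C@]23C[C@H]1CC[C@H]2[C@]1(C=O)CC[C@H](O)[C@@](C)(C(=O)O)[C@H]1[C@@H]3C(=O)O | target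

Total step count: 19. Longest linear sequence: 17 steps (1–4, 6–8, 10–19).

Steps most likely to fail

Step 11. The cycloaddition may be outrun by a [1,5]-hydrogen shift from the propargylic C15–H into the diene, by Z to E isomerisation of the enoate, or by acid-induced cleavage and oligomerisation of the dienol ether before the two hindered bonds form.

Step 16. Enolisation at C2 followed by Claisen closure onto a tert-butyl ester, retro-Claisen opening, or methylation from the α face may erode the ring A annulation. Fallback: setting out from 26, LiOH (THF/H2O, 0 °C) hydrolyses only the unhindered C3 methyl ester to the monoacid F1, which is equilibrated at C6 as its potassium carboxylate with KOtBu in t-BuOH, where no Claisen path is open. Treatment of that carboxylate with (COCl)2 and catalytic DMF gives the acid chloride F2, and a TiCl4/Bu3N-mediated intramolecular crossed Claisen acylation of the C19 tert-butyl ester enolate at low temperature returns to 27, which is methylated as in step 16 to reach 28.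

Step 19. Hindrance at C20 may stall the hydride addition, or over-reduction to the C20 alcohol with lactonisation onto the free C19 acid may occur. Fallback: setting out from 29, LiBH4 (THF, 0 → 40 °C) reduces the methyl ester and spares the two tert-butyl esters, giving di-tert-butyl 3β,20-dihydroxygibberell-16-ene-7,19-dioate F3, whose C19 tert-butyl ester resists lactonisation. Catalytic TEMPO with PhI(OAc)2 (CH2Cl2, 20 °C) should oxidise the primary alcohol in preference to the hindered axial secondary one to di-tert-butyl 3β-hydroxy-20-oxogibberell-16-ene-7,19-dioate F4, and Me3SiOTf/2,6-lutidine followed by H2O/MeOH, as in step 18, returns to 31.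

Further compounds
F1 | step 16 | C3 monoacid of 26 (6β-ester after equilibration) | C=C1C[C@]23C[C@H]1CC[C@H]2[C@](C(=O)OC)(CCC(=O)O)[C@@H](CC(=O)OC(C)(C)C)[C@@H]3C(=O)OC(C)(C)C
F2 | step 16 | C3 acid chloride of F1 | C=C1C[C@]23C[C@H]1CC[C@H]2[C@](C(=O)OC)(CCC(=O)Cl)[C@@H](CC(=O)OC(C)(C)C)[C@@H]3C(=O)OC(C)(C)C
F3 | step 19 | di-tert-butyl 3β,20-dihydroxygibberell-16-ene-7,19-dioate | C=C1C[C@]23C[C@H]1CC[C@H]2[C@]1(CO)CC[C@H](O)[C@@](C)(C(=O)OC(C)(C)C)[C@H]1[C@@H]3C(=O)OC(C)(C)C
F4 | step 19 | di-tert-butyl 3β-hydroxy-20-oxogibberell-16-ene-7,19-dioate | C=C1C[C@]23C[C@H]1CC[C@H]2[C@]1(C=O)CC[C@H](O)[C@@](C)(C(=O)OC(C)(C)C)[C@H]1[C@@H]3C(=O)OC(C)(C)C
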